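**Plan**

- Retrosynthesis: the allyl groups of ring B, the silyl group on the CH2O carbon and the 2‑O‑methyl group of ring A are removed first. Ring A is then cut at C1–C2 and C5–C6, and the ynoate that remains is cut at the depside C–O bond.
- Ring A allows this cut because its substituents (ester at C1, oxygen at C2 and C4, CH2O at C3, H at C5, methyl at C6) map onto a 1,1,3‑trioxygenated 2‑substituted butadiene (C2–C5) and a but‑2‑ynoate (C1 and C6).
- Forward: ring B comes from atraric acid (four steps) and is acylated on its 4‑hydroxyl with linear but‑2‑ynoic acid. The diene is made in four steps from methyl 3‑hydroxypropanoate. Ring A is then built on the ynoate by (4+2) cycloaddition and aromatization.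
- End game: O‑methylation of the ring A phenol, desilylation, deallylation.
- Stereochemistry: the target has no stereocentre and no configured double bond, so only the orientation of the cycloaddition has to be controlled.

Key step: step 10

Remark on the chemistry: racemic intermediates (12, 13, 17) and the double‑bond isomers of 11, 14, 15 and 16 are carried as mixtures, because these elements disappear on aromatization; their SMILES are written without descriptors.

**Route**

Step 1
Reactants: 1 methyl 2,4-dihydroxy-3,6-dimethylbenzoate (atraric acid)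
Product: 2 methyl 2-hydroxy-4-[(4-methoxybenzyl)oxy]-3,6-dimethylbenzoate
Conditions: PMBCl (1.05 equiv), K2CO3, acetone, reflux
Reagents that add atoms: 4-methoxybenzyl chloride, COc1ccc(CCl)cc1
Why: Williamson etherification should take place only at the free 4-hydroxyl, because the 2-hydroxyl is hydrogen-bonded to the ester carbonyl and flanked by the 3-methyl group.

Step 2
Reactants: 2 methyl 2-hydroxy-4-[(4-methoxybenzyl)oxy]-3,6-dimethylbenzoate
Product: 3 2-hydroxy-4-[(4-methoxybenzyl)oxy]-3,6-dimethylbenzoic acid
Conditions: KOH, DMSO/H2O (4:1), 80 °C; then 1 M HCl to pH 3, 0 °C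
Reagents that add atoms: potassium hydroxide, [K+].[OH-]
Why: Saponification of the hindered salicylate is forced by hot hydroxide in aqueous DMSO, the PMB ether is inert to base, and cold acidification should avoid decarboxylation of the electron-rich acid.

Step 3
Reactants: 3 2-hydroxy-4-[(4-methoxybenzyl)oxy]-3,6-dimethylbenzoic acid
Product: 5 allyl 2-(allyloxy)-4-[(4-methoxybenzyl)oxy]-3,6-dimethylbenzoate, via allyl ester phenol 4 (not isolated)
Conditions: allyl bromide (3 equiv), K2CO3, DMF, rt → 50 °C
Reagents that add atoms: allyl bromide, C=CCBr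
Why: Exhaustive O-alkylation (carboxylate alkylation followed by Williamson etherification) should first give ester 4 and, on warming with excess halide, alkylate the hydrogen-bonded phenol as well.

Step 4
Reactants: 5 allyl 2-(allyloxy)-4-[(4-methoxybenzyl)oxy]-3,6-dimethylbenzoate
Product: 6 allyl 2-(allyloxy)-4-hydroxy-3,6-dimethylbenzoate
Conditions: CF3CO2H, Et3SiH, CH2Cl2, 0 °C
Reagents that add atoms: none
Why: Acidolysis of the aryl 4-methoxybenzyl ether (ionization to the stabilized benzylic cation, which Et3SiH reduces before it can alkylate the liberated phenol) should leave the allyl ester and the allyl ether untouched.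

Step 5
Reactants: 6 allyl 2-(allyloxy)-4-hydroxy-3,6-dimethylbenzoate; 7 but-2-ynoic acid
Product: 8 allyl 2-(allyloxy)-4-(but-2-ynoyloxy)-3,6-dimethylbenzoate
Conditions: DCC, DMAP (5 mol %), CH2Cl2, 0 °C → rt
Reagents that add atoms: none
Why: Steglich esterification should be easy here, because the phenol has only one ortho substituent and the acid is linear, so the depside C–O bond is made before the crowding around C1 of ring A exists.

Step 6
Reactants: 9 methyl 3-hydroxypropanoate
Product: 10 methyl 3-[(tert-butyldiphenylsilyl)oxy]propanoate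
Conditions: TBDPSCl, imidazole, DMF, rt
Reagents that add atoms: tert-butyl(chloro)diphenylsilane, CC(C)(C)[Si](Cl)(c1ccccc1)c1ccccc1
Why: Imidazole-promoted silylation of a primary alcohol; the TBDPS ether is chosen because it should survive the acid of step 8 and the acidic work-up of step 10.

Step 7
Reactants: 10 methyl 3-[(tert-butyldiphenylsilyl)oxy]propanoate
Product: 12 methyl 2-{[(tert-butyldiphenylsilyl)oxy]methyl}-3-oxobutanoate (racemic), via lithium ester enolate 11 (not isolated)
Conditions: LiN(iPr)2, THF, −78 °C; then cannulation into AcCl, THF, −78 °C; AcOH quench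
Reagents that add atoms: acetyl chloride, CC(=O)Cl
Why: Claisen-type C-acylation of a lithium ester enolate with an acid chloride; inverse addition at −78 °C should outrun both β-elimination of silanolate and proton transfer from the product to unreacted enolate.

Step 8
Reactants: 12 methyl 2-{[(tert-butyldiphenylsilyl)oxy]methyl}-3-oxobutanoate
Product: 14 methyl 2-{[(tert-butyldiphenylsilyl)oxy]methyl}-3-methoxybut-2-enoate (mixture of double-bond isomers), via dimethyl ketal 13 (not isolated)
Conditions: HC(OMe)3 (solvent), camphorsulfonic acid (cat.), 40 °C; Et3N quench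
Reagents that add atoms: trimethyl orthoformate, COC(OC)OC
Why: Acid-catalysed ketalization with the orthoester followed by loss of methanol is the standard enol ether formation from α-substituted acetoacetates, and every double-bond isomer formed should lead to the same dienolate in step 9.

Step 9
Reactants: 14 methyl 2-{[(tert-butyldiphenylsilyl)oxy]methyl}-3-methoxybut-2-enoate
Product: 16 2-{[(tert-butyldiphenylsilyl)oxy]methyl}-1,3-dimethoxy-1-(trimethylsilyloxy)buta-1,3-diene, via lithium dienolate 15 (not isolated)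
Conditions: LiN(iPr)2, THF, −78 °C; then Me3SiCl, −78 °C → rt; pentane, filtration under argon, used crude
Reagents that add atoms: chlorotrimethylsilane, C[Si](C)(C)Cl
Why: Kinetic γ-deprotonation of the β-methoxy enoate (vinylogous enolate formation) and O-silylation of the dienolate by the hard silyl chloride should give the silyl ketene acetal diene, as for the parent and 2-alkyl members of this diene family.

Step 10
Reactants: 8 allyl 2-(allyloxy)-4-(but-2-ynoyloxy)-3,6-dimethylbenzoate; 16 2-{[(tert-butyldiphenylsilyl)oxy]methyl}-1,3-dimethoxy-1-(trimethylsilyloxy)buta-1,3-diene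
Product: 19 allyl 2-(allyloxy)-4-{[3-({[tert-butyl(diphenyl)silyl]oxy}methyl)-2-hydroxy-4-methoxy-6-methylbenzoyl]oxy}-3,6-dimethylbenzoate, via cyclohexa-1,4-diene cycloadduct 17 (not isolated), via aryl trimethylsilyl ether 18 (not isolated)
Conditions: 16 (2.5 equiv), toluene, 110 °C (sealed tube); then 0.5 M HCl, THF, 0 °C → rt
Reagents that add atoms: none
Why: This is a thermal, asynchronous (4+2) cycloaddition of normal electron demand in which the unsubstituted terminus of ketene acetal diene 16, made nucleophilic by three oxygen donors, bonds to the methyl-bearing β-carbon of ynoate 8 and the ketene acetal carbon then closes onto the α-carbon, forming the C5–C6 and C1–C2 bonds of ring A. The closest known reaction type is the Diels–Alder reaction of 1,3-dialkoxy-1-silyloxybutadienes with alkynoates followed by aromatization to 2-hydroxy-4-alkoxybenzoates. Ring A closes as a six-membered carbocycle by intermolecular union of a four-carbon and a two-carbon unit; adduct 17 then loses methanol from its mixed ketal to give aryl silyl ether 18, which dilute acid hydrolyses to the hydrogen-bonded phenol 19 while the TBDPS ether stays intact. No stereocentre has to be controlled, because the ketal carbon of 17 becomes aromatic. The one selectivity needed is the orientation (ester next to the ketal carbon, methyl next to the former diene CH2), which is secured by matching the polarized diene terminus with the electrophilic β-carbon of the ynoate, whose aryl ester lowers the LUMO further than an alkyl ester would. Any adduct that instead loses trimethylsilanol gives the 2-methyl ether 20 directly, so both modes of aromatization converge after step 11.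

Step 11
Reactants: 19 allyl 2-(allyloxy)-4-{[3-({[tert-butyl(diphenyl)silyl]oxy}methyl)-2-hydroxy-4-methoxy-6-methylbenzoyl]oxy}-3,6-dimethylbenzoate
Product: 20 allyl 2-(allyloxy)-4-{[3-({[tert-butyl(diphenyl)silyl]oxy}methyl)-2,4-dimethoxy-6-methylbenzoyl]oxy}-3,6-dimethylbenzoate
Conditions: MeI, K2CO3, DMF, 40 °C
Reagents that add atoms: iodomethane, CI
Why: Williamson methylation of the only free hydroxyl in the molecule; carbonate in DMF should break the hydrogen bond to the ester without attacking the hindered aryl ester or the allyl ester.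

Step 12
Reactants: 20 allyl 2-(allyloxy)-4-{[3-({[tert-butyl(diphenyl)silyl]oxy}methyl)-2,4-dimethoxy-6-methylbenzoyl]oxy}-3,6-dimethylbenzoate
Product: 21 allyl 2-(allyloxy)-4-{[3-(hydroxymethyl)-2,4-dimethoxy-6-methylbenzoyl]oxy}-3,6-dimethylbenzoate
Conditions: Bu4NF, AcOH (1:1), THF, rt
Reagents that add atoms: none
Why: Fluoride-induced desilylation, buffered with acetic acid so that neither fluoride nor the liberated alkoxide attacks the aryl ester; the benzylic alcohol is meta to the ester carbonyl and cannot lactonize.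

Step 13
Reactants: 21 allyl 2-(allyloxy)-4-{[3-(hydroxymethyl)-2,4-dimethoxy-6-methylbenzoyl]oxy}-3,6-dimethylbenzoate
Product: 22 2-hydroxy-4-{[3-(hydroxymethyl)-2,4-dimethoxy-6-methylbenzoyl]oxy}-3,6-dimethylbenzoic acid (target, CNP0372912.0)
Conditions: Pd(PPh3)4 (5 mol %, zerovalent palladium), morpholine, THF, rt; then aqueous citric acid
Reagents that add atoms: none
Why: Tsuji–Trost deallylation, in which zerovalent palladium ionizes both the allyl ester and the aryl allyl ether to π-allyl complexes that morpholine traps, should free the acid and the phenol under conditions that leave the depside ester and the benzylic alcohol alone.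

**Compound list**

1 | methyl 2,4-dihydroxy-3,6-dimethylbenzoate (atraric acid) | COC(=O)c1c(C)cc(O)c(C)c1O | starting material
2 | methyl 2-hydroxy-4-[(4-methoxybenzyl)oxy]-3,6-dimethylbenzoate | COC(=O)c1c(C)cc(OCc2ccc(OC)cc2)c(C)c1O | intermediate
3 | 2-hydroxy-4-[(4-methoxybenzyl)oxy]-3,6-dimethylbenzoic acid | OC(=O)c1c(C)cc(OCc2ccc(OC)cc2)c(C)c1O | intermediate
4 | allyl 2-hydroxy-4-[(4-methoxybenzyl)oxy]-3,6-dimethylbenzoate | C=CCOC(=O)c1c(C)cc(OCc2ccc(OC)cc2)c(C)c1O | intermediate (not isolated)
5 | allyl 2-(allyloxy)-4-[(4-methoxybenzyl)oxy]-3,6-dimethylbenzoate | C=CCOC(=O)c1c(C)cc(OCc2ccc(OC)cc2)c(C)c1OCC=C | intermediate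
6 | allyl 2-(allyloxy)-4-hydroxy-3,6-dimethylbenzoate | C=CCOC(=O)c1c(C)cc(O)c(C)c1OCC=C | intermediate
7 | but-2-ynoic acid | CC#CC(=O)O | starting material
8 | allyl 2-(allyloxy)-4-(but-2-ynoyloxy)-3,6-dimethylbenzoate (ring B aryl ynoate) | CC#CC(=O)Oc1cc(C)c(C(=O)OCC=C)c(OCC=C)c1C | intermediate
9 | methyl 3-hydroxypropanoate | COC(=O)CCO | starting material
10 | methyl 3-[(tert-butyldiphenylsilyl)oxy]propanoate | COC(=O)CCO[Si](c1ccccc1)(c1ccccc1)C(C)(C)C | intermediate
11 | lithium enolate of 10 | [Li]OC(OC)=CCO[Si](c1ccccc1)(c1ccccc1)C(C)(C)C | intermediate (not isolated)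
12 | methyl 2-{[(tert-butyldiphenylsilyl)oxy]methyl}-3-oxobutanoate (racemic) | COC(=O)C(CO[Si](c1ccccc1)(c1ccccc1)C(C)(C)C)C(C)=O | intermediate
13 | methyl 2-{[(tert-butyldiphenylsilyl)oxy]methyl}-3,3-dimethoxybutanoate (racemic) | COC(=O)C(CO[Si](c1ccccc1)(c1ccccc1)C(C)(C)C)C(C)(OC)OC | intermediate (not isolated)
14 | methyl 2-{[(tert-butyldiphenylsilyl)oxy]methyl}-3-methoxybut-2-enoate (isomer mixture) | COC(=O)C(CO[Si](c1ccccc1)(c1ccccc1)C(C)(C)C)=C(C)OC | intermediate
15 | lithium dienolate of 14 | [Li]OC(OC)=C(CO[Si](c1ccccc1)(c1ccccc1)C(C)(C)C)C(OC)=C | intermediate (not isolated)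
16 | 2-{[(tert-butyldiphenylsilyl)oxy]methyl}-1,3-dimethoxy-1-(trimethylsilyloxy)buta-1,3-diene | C=C(OC)C(CO[Si](c1ccccc1)(c1ccccc1)C(C)(C)C)=C(OC)O[Si](C)(C)C | intermediate
17 | cyclohexa-1,4-diene cycloadduct: aryl 4,6-dimethoxy-2-methyl-5-(silyloxymethyl)-6-(trimethylsilyloxy)cyclohexa-1,4-diene-1-carboxylate of phenol 6 (racemic) | CC1=C(C(=O)Oc2cc(C)c(C(=O)OCC=C)c(OCC=C)c2C)C(OC)(O[Si](C)(C)C)C(CO[Si](c2ccccc2)(c2ccccc2)C(C)(C)C)=C(OC)C1 | intermediate (not isolated)
18 | allyl 2-(allyloxy)-4-{[3-({[tert-butyl(diphenyl)silyl]oxy}methyl)-4-methoxy-6-methyl-2-(trimethylsilyloxy)benzoyl]oxy}-3,6-dimethylbenzoate | COc1cc(C)c(C(=O)Oc2cc(C)c(C(=O)OCC=C)c(OCC=C)c2C)c(O[Si](C)(C)C)c1CO[Si](c3ccccc3)(c3ccccc3)C(C)(C)C | intermediate (not isolated)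
19 | allyl 2-(allyloxy)-4-{[3-({[tert-butyl(diphenyl)silyl]oxy}methyl)-2-hydroxy-4-methoxy-6-methylbenzoyl]oxy}-3,6-dimethylbenzoate | COc1cc(C)c(C(=O)Oc2cc(C)c(C(=O)OCC=C)c(OCC=C)c2C)c(O)c1CO[Si](c3ccccc3)(c3ccccc3)C(C)(C)C | intermediate
20 | allyl 2-(allyloxy)-4-{[3-({[tert-butyl(diphenyl)silyl]oxy}methyl)-2,4-dimethoxy-6-methylbenzoyl]oxy}-3,6-dimethylbenzoate | COc1cc(C)c(C(=O)Oc2cc(C)c(C(=O)OCC=C)c(OCC=C)c2C)c(OC)c1CO[Si](c3ccccc3)(c3ccccc3)C(C)(C)C | intermediate
21 | allyl 2-(allyloxy)-4-{[3-(hydroxymethyl)-2,4-dimethoxy-6-methylbenzoyl]oxy}-3,6-dimethylbenzoate | COc1cc(C)c(C(=O)Oc2cc(C)c(C(=O)OCC=C)c(OCC=C)c2C)c(OC)c1CO | intermediate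
22 | 2-hydroxy-4-{[3-(hydroxymethyl)-2,4-dimethoxy-6-methylbenzoyl]oxy}-3,6-dimethylbenzoic acid | COc1cc(C)c(C(=O)Oc2cc(C)c(C(=O)O)c(O)c2C)c(OC)c1CO | target

**Summary**

Total step count: 13.
Longest linear sequence: 9 steps (steps 1–5 and 10–13, from atraric acid); the diene branch is 4 steps (steps 6–9) before the convergence.

**Steps most likely to fail**

1. Step 10. The β-methyl-substituted ynoate may add too slowly, so that the diene is consumed by silyl migration or adventitious hydrolysis and, at higher temperature, the aryl allyl ether begins to rearrange sigmatropically. The fallback changes the dienophile to an allenoate, which is more reactive towards electron-rich dienes and aromatizes to the same arene. It sets out from phenol 6. Carbodiimide esterification with but-3-ynoic acid (DCC, CH2Cl2, 0 °C) would give allyl 2-(allyloxy)-4-(but-3-ynoyloxy)-3,6-dimethylbenzoate F1, and catalytic Et3N should isomerize it to allyl 2-(allyloxy)-4-(buta-2,3-dienoyloxy)-3,6-dimethylbenzoate F2. Diene 16 should add across the α,β-double bond of F2 at 25–60 °C with the same orientation to give the 6-methylene cycloadduct F3. Loss of methanol and tautomerization of the exocyclic double bond into the ring would give aryl silyl ether 18, and the acidic work-up comes back to the route at 19.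

2. Step 9. The dienolate may expel silanolate by β-elimination, the tetrasubstituted enoate may resist γ-deprotonation, or the silyl ketene acetal may hydrolyse on handling. The fallback attaches the hydroxymethyl carbon after ring A is built and sets out from ynoate 8. Commercial methyl (E)-3-methoxybut-2-enoate is converted (LiN(iPr)2, then Me3SiCl, THF, −78 °C), by way of its lithium dienolate F4, into 1,3-dimethoxy-1-(trimethylsilyloxy)buta-1,3-diene F5. Cycloaddition with 8 under the conditions of step 10 should pass through the cyclohexa-1,4-diene cycloadduct F6 and the aryl trimethylsilyl ether F7 to give allyl 2-(allyloxy)-4-[(2-hydroxy-4-methoxy-6-methylbenzoyl)oxy]-3,6-dimethylbenzoate F8. Magnesium-mediated ortho-formylation (MgCl2, Et3N, paraformaldehyde, MeCN, reflux) should place the aldehyde at C3, the only free position ortho to the phenol, to give allyl 2-(allyloxy)-4-[(3-formyl-2-hydroxy-4-methoxy-6-methylbenzoyl)oxy]-3,6-dimethylbenzoate F9. Methylation (MeI, K2CO3, DMF) would give allyl 2-(allyloxy)-4-[(3-formyl-2,4-dimethoxy-6-methylbenzoyl)oxy]-3,6-dimethylbenzoate F10, and reduction of the aldehyde (NaBH4, THF/MeOH, 0 °C) comes back to the route at 21.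

3. Step 7. The ester enolate may lose silanolate by β-elimination to give methyl acrylate, and proton transfer from the β-keto ester to unreacted enolate may cap the conversion. The fallback makes the C–C bond from an enolate that has no leaving group in the β-position and sets out from 9. Double deprotonation (LiN(iPr)2, 2.2 equiv, THF, −50 → −20 °C) gives the dilithium alkoxide enolate F11, whose aldol addition to acetaldehyde at −78 °C should give methyl 3-hydroxy-2-(hydroxymethyl)butanoate F12 as a mixture of diastereomers. Selective silylation of the primary hydroxyl (TBDPSCl, imidazole, CH2Cl2, 0 °C) gives methyl 2-{[(tert-butyldiphenylsilyl)oxy]methyl}-3-hydroxybutanoate F13, and Dess–Martin oxidation (CH2Cl2, rt) comes back to the route at 12.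

**Further compounds**

F1 | step 10 | allyl 2-(allyloxy)-4-(but-3-ynoyloxy)-3,6-dimethylbenzoate | C#CCC(=O)Oc1cc(C)c(C(=O)OCC=C)c(OCC=C)c1C
F2 | step 10 | allyl 2-(allyloxy)-4-(buta-2,3-dienoyloxy)-3,6-dimethylbenzoate | C=C=CC(=O)Oc1cc(C)c(C(=O)OCC=C)c(OCC=C)c1C
F3 | step 10 | 6-methylene cycloadduct: aryl 2,4-dimethoxy-6-methylidene-3-(silyloxymethyl)-2-(trimethylsilyloxy)cyclohex-3-ene-1-carboxylate of phenol 6 | C=C1CC(OC)=C(CO[Si](c2ccccc2)(c2ccccc2)C(C)(C)C)C(OC)(O[Si](C)(C)C)C1C(=O)Oc3cc(C)c(C(=O)OCC=C)c(OCC=C)c3C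
F4 | step 9 | lithium dienolate of methyl 3-methoxybut-2-enoate | [Li]OC(OC)=CC(OC)=C
F5 | step 9 | 1,3-dimethoxy-1-(trimethylsilyloxy)buta-1,3-diene | C=C(OC)C=C(OC)O[Si](C)(C)C
F6 | step 9 | cyclohexa-1,4-diene cycloadduct of 8 and F5 | CC1=C(C(=O)Oc2cc(C)c(C(=O)OCC=C)c(OCC=C)c2C)C(OC)(O[Si](C)(C)C)C=C(OC)C1
F7 | step 9 | allyl 2-(allyloxy)-4-{[4-methoxy-6-methyl-2-(trimethylsilyloxy)benzoyl]oxy}-3,6-dimethylbenzoate | COc1cc(C)c(C(=O)Oc2cc(C)c(C(=O)OCC=C)c(OCC=C)c2C)c(O[Si](C)(C)C)c1
F8 | step 9 | allyl 2-(allyloxy)-4-[(2-hydroxy-4-methoxy-6-methylbenzoyl)oxy]-3,6-dimethylbenzoate | COc1cc(C)c(C(=O)Oc2cc(C)c(C(=O)OCC=C)c(OCC=C)c2C)c(O)c1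
F9 | step 9 | allyl 2-(allyloxy)-4-[(3-formyl-2-hydroxy-4-methoxy-6-methylbenzoyl)oxy]-3,6-dimethylbenzoate | COc1cc(C)c(C(=O)Oc2cc(C)c(C(=O)OCC=C)c(OCC=C)c2C)c(O)c1C=O
F10 | step 9 | allyl 2-(allyloxy)-4-[(3-formyl-2,4-dimethoxy-6-methylbenzoyl)oxy]-3,6-dimethylbenzoate | COc1cc(C)c(C(=O)Oc2cc(C)c(C(=O)OCC=C)c(OCC=C)c2C)c(OC)c1C=O
F11 | step 7 | dilithium alkoxide enolate of methyl 3-hydroxypropanoate | [Li]OCC=C(OC)O[Li]
F12 | step 7 | methyl 3-hydroxy-2-(hydroxymethyl)butanoate (diastereomer mixture) | COC(=O)C(CO)C(C)O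
F13 | step 7 | methyl 2-{[(tert-butyldiphenylsilyl)oxy]methyl}-3-hydroxybutanoate (diastereomer mixture) | COC(=O)C(CO[Si](c1ccccc1)(c1ccccc1)C(C)(C)C)C(C)O
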